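Count the nucleophile.

| flask | solid electrophile | nucleophile | remark | time |
|---|---|---|---|---|
| teal | 6.7 mM | 1.2 equiv | run made earlier |  |
| amber | 15 mM | 1.2 equiv | run made earlier |  |
| flask | 10 mM | 1.20 equiv |  | 10 d |

- teal (time / d: solid electrophile / %, target / %): 1.04: 24, 39; 2.00: 0, 58; 5.00: 0, 76; 12.0: 2, 84
- amber (time / d: solid electrophile / %, target / %): 1.67: 37, 47; 4.00: 14, 67; 8.00: 2, 79; 12.0: 0, 85

(standard deviation of a reading: 1.5 percentage points)

- at the start none of the solid electrophile is in solution
- what has only dissolved of solid electrophile counts as not reacted
- what has gone from electrophile into another species counts as reacted, even if it can come back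
- the earlier runs do not show how much of nucleophile is bound; that part of a forecast is a guess

- part of the solid electrophile that has reacted (what has only dissolved counts as not reacted) at 10 d
- share of the unused nucleophile that is free and not bound as protonated nucleophile, at 10 d

The solid electrophile is the limiting reagent by charge, but I take it that each electrophile that turns into target costs one nucleophile and sets free one acid, and that this acid can hold a further nucleophile as protonated nucleophile. Per electrophile charged, the acid grows with the part turned into target while the unused nucleophile is the charged equivalents minus that part. The two meet at the crossover, 60.0%, half the equivalents charged. Beyond it, acid made outnumbers unused nucleophile.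

The teal run has the same equivalents as the flask and a lower concentration, so it has the same crossover. Its target reads 58% at 2.00 d, about the crossover, then gains 18 percentage points by 5.00 d and 8 points more by 12.0 d. The amber run, with about twice the teal concentration, reads 85% at 12.0 d beside the teal 84%. I therefore expect target in the flask near these readings, past the crossover, with 3.60 mM of nucleophile unused, free and bound together, against 8.40 mM of acid made. How much of that nucleophile is bound the earlier runs do not show, so that part stays a guess.

The forecast gives 83% reacted (79% to 87%) and 16% free (6% to 35%), holding that “released acid must be binding nucleophile”.

The flask gives 92.6% reacted and 8.88% free.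

    electrophile + nucleophile → acid set free + target (k = 21.0 L mol⁻¹ h⁻¹)
    nucleophile + acid set free ⇌ protonated nucleophile, settled at all times (K = 1900 L mol⁻¹)
    solid electrophile ⇌ electrophile, rate k3*(cs3 - [electrophile]) while solid is left; crystals form when [electrophile] > cs3 (solubility = 1.50 mM, k = 0.410 h⁻¹)
    electrophile ⇌ dormant form (K = 0.960, k = 0.210 h⁻¹)
    target → over-reaction product (k = 9.30 × 10⁻⁵ h⁻¹)

While solid electrophile stood in the flask, 41.8% at 1.00 d, it fed electrophile, which went on to target and into the dormant form, 10.3% by then. With the solid at 0% by 5.00 d, electrophile and dormant form fell together to 7.36% and 7.17% at 10 d, and the dormant form counts as reacted. Target then stands at 84.0%, past the crossover, with 5.40 mM of acid unbound. The neighbour with 3.00 equiv of nucleophile has its crossover at 150%, above its target of 98.0%, and its free share is 52.4%.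

The earlier runs and the new flask are simulated for an exercise; noise was put on by code.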